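**Retrosynthetic overview**
- Target ⇒ removal of two O-benzyl groups; side-chain carbinol ⇒ chelation-controlled reduction of an aryl ketone; aryl ether ⇒ SN2 (inversion) of the ring B phenoxide on an (S)-lactate-derived α-tosyloxy ketone.
- Ring A–oxolane bond ⇒ aryllithium addition to a γ-lactone, then ionic hydrogenation of the hemiketal (hydride anti to the cis methyl pair).
- γ-Lactone ⇒ Felkin reduction/lactonisation of an anti-2,3-dimethyl-4-aryl-4-oxobutanoic acid ⇒ Rh-catalysed enantioselective arylation of meso-2,3-dimethylsuccinic anhydride.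
- Two ring B units are joined through their phenol oxygens by a di-tert-butylsilylene bridge (protecting group and tether in one), so the core is built in two directions; fluoride cuts the bridge in the etherification step.
- Ring formation: the oxolane is the only ring built; it is closed twice in one operation as the two lactone rings (step 4) and kept to the end; the three arenes are bought.

Assumption: ring A = free guaiacyl ring on the oxolane, ring B = guaiacyl ring carrying the ether side chain, ring C = side-chain guaiacyl ring; the minor heterochiral dimer from the desymmetrisation is removed by chromatography at the bis-lactone stage.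

**Route**

Step 1
Reactants: 1 2,3-dimethylmaleic anhydride
Product: 2 meso-2,3-dimethylsuccinic anhydride [(3R,4S)-3,4-dimethyloxolane-2,5-dione]
Conditions: H2 (4 atm), 10 wt % Pd/C, EtOAc, rt
Reagents that add atoms: none
Why: Heterogeneous catalytic hydrogenation adds both hydrogens to one face of the tetrasubstituted alkene, so the two methyls end up cis (meso, no absolute stereochemistry yet).

Step 2
Reactants: 3 4-bromo-2-methoxyphenol (2 equiv)
Product: 4 bis(4-bromo-2-methoxyphenoxy)di-tert-butylsilane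
Conditions: NaH (2.1 equiv), THF, 0 °C; t-Bu2Si(OTf)2 (0.5 equiv), 0 → 50 °C
Reagents that add atoms: di-tert-butylsilyl bis(trifluoromethanesulfonate), CC(C)(C)[Si](OS(=O)(=O)C(F)(F)F)(OS(=O)(=O)C(F)(F)F)C(C)(C)C
Why: Double O-silylation (nucleophilic substitution at silicon) by the sodium phenoxide gives a hindered silylene bridge that protects both phenols, survives organolithiums, hydride and BF3 at low temperature, and is cleaved by fluoride.

Step 3
Reactants: 4 bis(4-bromo-2-methoxyphenoxy)di-tert-butylsilane; 2 meso-2,3-dimethylsuccinic anhydride (2.4 equiv)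
Product: 7 4,4'-[(di-tert-butylsilanediyl)bis(oxy-3-methoxy-4,1-phenylene)]bis[(2R,3S)-2,3-dimethyl-4-oxobutanoic acid], via dilithio silane 5 (not isolated), via bis(arylzinc triflate) 6 (not isolated)
Conditions: t-BuLi (4.2 equiv), THF, −78 °C; Zn(OTf)2 (2.2 equiv), −78 °C → rt; then 2, [RhCl(cod)]2 (4 mol %), TADDOL-derived P–NMe2 phosphoramidite (8 mol %, the enantiomer that gives the 2R,3S acid), THF, 50 °C; aq. HCl work-up
Reagents that add atoms: none
Why: Rh-catalysed enantioselective desymmetrising acyl cross-coupling of a meso anhydride with an arylzinc: the chiral ligand makes Rh insert into one of the two enantiotopic C(=O)–O bonds, so each ketone sits next to the S methine and each acid next to the R methine, and because the two ends react independently most of the minor enantiomeric outcome ends up in a separable heterochiral dimer.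

Step 4
Reactants: 7 silylene-bridged bis(keto acid)
Product: 9 5,5'-[(di-tert-butylsilanediyl)bis(oxy-3-methoxy-4,1-phenylene)]bis[(3R,4S,5S)-3,4-dimethyloxolan-2-one], via bis(hydroxy acid) 8 (not isolated)
Conditions: LiBH(s-Bu)3 (5 equiv), THF, −78 °C; then 2 M HCl, THF, rt
Reagents that add atoms: none
Why: Felkin–Anh reduction followed by acid lactonisation: the bulky hydride attacks each aryl ketone anti to the branched chain to give the (4S)-carbinols, which close onto the acids, so both oxolanone rings form in this one operation with aryl trans to the neighbouring methyl and the cis-dimethyl pair intact.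

Step 5
Reactants: 9 silylene-bridged bis-lactone; 10 1-(benzyloxy)-4-bromo-2-methoxybenzene (2.6 equiv)
Product: 13 di-tert-butylbis{4-[(2S,3S,4R,5S)-5-(4-benzyloxy-3-methoxyphenyl)-3,4-dimethyloxolan-2-yl]-2-methoxyphenoxy}silane, via aryllithium 11 (not isolated), via bis-lactol 12 (not isolated)
Conditions: 10, n-BuLi (2.5 equiv), THF, −78 °C; add 9, −78 °C; H2O quench, solvent switch to CH2Cl2; Et3SiH (6 equiv), BF3·OEt2 (4 equiv), −78 °C
Reagents that add atoms: none
Why: Aryllithium 1,2-addition to each lactone gives the cyclic hemiketals, and BF3-promoted ionic hydrogenation of the 2-aryl oxocarbenium ions delivers hydride from the face opposite the two cis methyls, which places ring A cis to them (5S); the low temperature prevents epimerisation of this kinetic centre.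

Step 6
Reactants: 14 ethyl (S)-lactate
Product: 15 (S)-2-hydroxy-N-methoxy-N-methylpropanamide
Conditions: MeNH(OMe)·HCl (1.5 equiv), i-PrMgCl (4 equiv), THF, −20 → 0 °C; aq. HCl work-up
Reagents that add atoms: N,O-dimethylhydroxylamine hydrochloride, CNOC.Cl
Why: Weinreb amide formation by aminolysis of the ester with the magnesium amide; the carbinol stereocentre is not involved.

Step 7
Reactants: 15 (S)-2-hydroxy-N-methoxy-N-methylpropanamide; 10 1-(benzyloxy)-4-bromo-2-methoxybenzene (1.4 equiv)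
Product: 17 (S)-1-[4-(benzyloxy)-3-methoxyphenyl]-2-hydroxypropan-1-one, via arylmagnesium bromide 16 (not isolated)
Conditions: 10, Mg turnings (1.5 equiv), I2 (cat.), THF, 40 °C; separately 15, i-PrMgCl (1.0 equiv), THF, −20 °C; add the Grignard solution, −20 → 0 °C; aq. HCl work-up
Reagents that add atoms: none
Why: Weinreb ketone synthesis with a Grignard reagent: i-PrMgCl first turns the free hydroxyl into its magnesium alkoxide, the arylmagnesium bromide then adds once to give a chelated tetrahedral intermediate that releases the ketone only on work-up, and the S centre is untouched.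

Step 8
Reactants: 17 (S)-1-[4-(benzyloxy)-3-methoxyphenyl]-2-hydroxypropan-1-one
Product: 18 (S)-1-[4-(benzyloxy)-3-methoxyphenyl]-1-oxopropan-2-yl 4-methylbenzenesulfonate
Conditions: TsCl (1.3 equiv), Et3N, DMAP (cat.), CH2Cl2, 0 °C
Reagents that add atoms: 4-methylbenzenesulfonyl chloride, Cc1ccc(S(=O)(=O)Cl)cc1
Why: O-Sulfonylation (tosylation) takes place at oxygen, so the S configuration is retained and the carbinol carbon becomes an SN2 electrophile.

Step 9
Reactants: 13 silylene-bridged bis-oxolane; 18 (S)-tosylate (2.2 equiv)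
Product: 20 (R)-1-[4-(benzyloxy)-3-methoxyphenyl]-2-{4-[(2S,3S,4R,5S)-5-(4-benzyloxy-3-methoxyphenyl)-3,4-dimethyloxolan-2-yl]-2-methoxyphenoxy}propan-1-one, via cesium phenoxide 19 (not isolated)
Conditions: CsF (3 equiv), DMF, rt; then 18, 0 °C → rt
Reagents that add atoms: none
Why: Fluoride cuts both aryl O–Si bonds and each cesium phenoxide displaces the α-keto tosylate in an SN2 Williamson etherification, which inverts the side-chain carbon from S to R.

Step 10
Reactants: 20 keto ether
Product: 21 (1S,2R)-1-[4-(benzyloxy)-3-methoxyphenyl]-2-{4-[(2S,3S,4R,5S)-5-(4-benzyloxy-3-methoxyphenyl)-3,4-dimethyloxolan-2-yl]-2-methoxyphenoxy}propan-1-ol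
Conditions: Zn(BH4)2 (1.5 equiv), Et2O–THF, −30 → 0 °C
Reagents that add atoms: none
Why: Chelation-controlled (Cram chelate) reduction: zinc ties the carbonyl to the α-aryloxy oxygen and hydride adds from the side of the small hydrogen, which gives the erythro (1S,2R) alcohol.

Step 11
Reactants: 21 dibenzyl ether of the target
Product: 22 CNP0171079.3 [(1S,2R)-1-(4-hydroxy-3-methoxyphenyl)-2-{4-[(2S,3S,4R,5S)-5-(4-hydroxy-3-methoxyphenyl)-3,4-dimethyloxolan-2-yl]-2-methoxyphenoxy}propan-1-ol]
Conditions: H2 (1 atm), 10 wt % Pd/C, EtOAc, rt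
Reagents that add atoms: none
Why: Catalytic hydrogenolysis removes both aryl benzyl ethers; under neutral conditions at 1 atm the oxolane C–O bonds and the secondary benzylic alcohol are left alone and no stereocentre changes.

**Compound list**

1 | 2,3-dimethylmaleic anhydride | CC1=C(C)C(=O)OC1=O | starting material
2 | meso-2,3-dimethylsuccinic anhydride | C[C@H]1C(=O)OC(=O)[C@H]1C | intermediate
3 | 4-bromo-2-methoxyphenol | COc1cc(Br)ccc1O | starting material
4 | bis(4-bromo-2-methoxyphenoxy)di-tert-butylsilane | COc1cc(Br)ccc1O[Si](Oc1ccc(Br)cc1OC)(C(C)(C)C)C(C)(C)C | intermediate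
5 | di-tert-butylbis(4-lithio-2-methoxyphenoxy)silane | COc1cc([Li])ccc1O[Si](Oc1ccc([Li])cc1OC)(C(C)(C)C)C(C)(C)C | intermediate
6 | bis(arylzinc triflate) of the silylene-bridged diaryl ether | COc1cc([Zn]OS(=O)(=O)C(F)(F)F)ccc1O[Si](Oc1ccc([Zn]OS(=O)(=O)C(F)(F)F)cc1OC)(C(C)(C)C)C(C)(C)C | intermediate
7 | 4,4'-[(di-tert-butylsilanediyl)bis(oxy-3-methoxy-4,1-phenylene)]bis[(2R,3S)-2,3-dimethyl-4-oxobutanoic acid] | OC(=O)[C@H](C)[C@H](C)C(=O)c1ccc(O[Si](Oc2ccc(C(=O)[C@@H](C)[C@@H](C)C(=O)O)cc2OC)(C(C)(C)C)C(C)(C)C)c(OC)c1 | intermediate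
8 | 4,4'-[(di-tert-butylsilanediyl)bis(oxy-3-methoxy-4,1-phenylene)]bis[(2R,3S,4S)-4-hydroxy-2,3-dimethylbutanoic acid] | OC(=O)[C@H](C)[C@H](C)[C@H](O)c1ccc(O[Si](Oc2ccc([C@@H](O)[C@@H](C)[C@@H](C)C(=O)O)cc2OC)(C(C)(C)C)C(C)(C)C)c(OC)c1 | intermediate
9 | 5,5'-[(di-tert-butylsilanediyl)bis(oxy-3-methoxy-4,1-phenylene)]bis[(3R,4S,5S)-3,4-dimethyloxolan-2-one] | O=C1O[C@H](c2ccc(O[Si](Oc3ccc([C@H]4OC(=O)[C@H](C)[C@@H]4C)cc3OC)(C(C)(C)C)C(C)(C)C)c(OC)c2)[C@@H](C)[C@H]1C | intermediate
10 | 1-(benzyloxy)-4-bromo-2-methoxybenzene | COc1cc(Br)ccc1OCc1ccccc1 | starting material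
11 | [4-(benzyloxy)-3-methoxyphenyl]lithium | COc1cc([Li])ccc1OCc1ccccc1 | intermediate
12 | 5,5'-[(di-tert-butylsilanediyl)bis(oxy-3-methoxy-4,1-phenylene)]bis[(3R,4S,5S)-2-(4-benzyloxy-3-methoxyphenyl)-3,4-dimethyloxolan-2-ol] (C2 epimers) | COc1cc(C2(O)O[C@H](c3ccc(O[Si](Oc4ccc([C@H]5OC(O)(c6ccc(OCc7ccccc7)c(OC)c6)[C@H](C)[C@@H]5C)cc4OC)(C(C)(C)C)C(C)(C)C)c(OC)c3)[C@@H](C)[C@H]2C)ccc1OCc1ccccc1 | intermediate
13 | di-tert-butylbis{4-[(2S,3S,4R,5S)-5-(4-benzyloxy-3-methoxyphenyl)-3,4-dimethyloxolan-2-yl]-2-methoxyphenoxy}silane | COc1cc([C@H]2O[C@H](c3ccc(O[Si](Oc4ccc([C@H]5O[C@H](c6ccc(OCc7ccccc7)c(OC)c6)[C@H](C)[C@@H]5C)cc4OC)(C(C)(C)C)C(C)(C)C)c(OC)c3)[C@@H](C)[C@H]2C)ccc1OCc1ccccc1 | intermediate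
14 | ethyl (S)-lactate | CCOC(=O)[C@H](C)O | starting material
15 | (S)-2-hydroxy-N-methoxy-N-methylpropanamide | CON(C)C(=O)[C@H](C)O | intermediate
16 | [4-(benzyloxy)-3-methoxyphenyl]magnesium bromide | COc1cc([Mg]Br)ccc1OCc1ccccc1 | intermediate
17 | (S)-1-[4-(benzyloxy)-3-methoxyphenyl]-2-hydroxypropan-1-one | COc1cc(C(=O)[C@H](C)O)ccc1OCc1ccccc1 | intermediate
18 | (S)-1-[4-(benzyloxy)-3-methoxyphenyl]-1-oxopropan-2-yl 4-methylbenzenesulfonate | COc1cc(C(=O)[C@H](C)OS(=O)(=O)c2ccc(C)cc2)ccc1OCc1ccccc1 | intermediate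
19 | cesium 4-[(2S,3S,4R,5S)-5-(4-benzyloxy-3-methoxyphenyl)-3,4-dimethyloxolan-2-yl]-2-methoxyphenolate | COc1cc([C@H]2O[C@H](c3ccc([O-])c(OC)c3)[C@@H](C)[C@H]2C)ccc1OCc1ccccc1.[Cs+] | intermediate
20 | (R)-1-[4-(benzyloxy)-3-methoxyphenyl]-2-{4-[(2S,3S,4R,5S)-5-(4-benzyloxy-3-methoxyphenyl)-3,4-dimethyloxolan-2-yl]-2-methoxyphenoxy}propan-1-one | COc1cc([C@H]2O[C@H](c3ccc(O[C@H](C)C(=O)c4ccc(OCc5ccccc5)c(OC)c4)c(OC)c3)[C@@H](C)[C@H]2C)ccc1OCc1ccccc1 | intermediate
21 | (1S,2R)-1-[4-(benzyloxy)-3-methoxyphenyl]-2-{4-[(2S,3S,4R,5S)-5-(4-benzyloxy-3-methoxyphenyl)-3,4-dimethyloxolan-2-yl]-2-methoxyphenoxy}propan-1-ol | COc1cc([C@H]2O[C@H](c3ccc(O[C@H](C)[C@@H](O)c4ccc(OCc5ccccc5)c(OC)c4)c(OC)c3)[C@@H](C)[C@H]2C)ccc1OCc1ccccc1 | intermediate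
22 | CNP0171079.3, (1S,2R)-1-(4-hydroxy-3-methoxyphenyl)-2-{4-[(2S,3S,4R,5S)-5-(4-hydroxy-3-methoxyphenyl)-3,4-dimethyloxolan-2-yl]-2-methoxyphenoxy}propan-1-ol | COc1cc([C@H]2O[C@H](c3ccc(O[C@H](C)[C@@H](O)c4ccc(O)c(OC)c4)c(OC)c3)[C@@H](C)[C@H]2C)ccc1O | target

**Step count**

Total: 11 steps. Longest linear sequence: 7 steps (2 → 3 → 4 → 5 → 9 → 10 → 11; also 7 if counted from step 1). The side-chain branch is steps 6 → 7 → 8.

**Steps most likely to fail, with fallbacks**

Step 3 (double Rh-catalysed desymmetrisation on a tethered bis-arylzinc; both ends must couple with high ee). The fallback sets out from 2 and comes back at 9. Methanolysis of 2 with a cinchona alkaloid (quinine or quinidine, whichever opens the carbonyl next to the R methine) gives the hemiester (2S,3R)-4-methoxy-2,3-dimethyl-4-oxobutanoic acid F1. Oxalyl chloride converts it into the acid chloride methyl (2R,3S)-4-chloro-2,3-dimethyl-4-oxobutanoate F2. Pd(PPh3)4-catalysed acylative Negishi coupling of F2 with the bis(arylzinc) 6 (made from 4 as in step 3) gives the silylene-bridged bis(keto ester) dimethyl 4,4'-[(di-tert-butylsilanediyl)bis(oxy-3-methoxy-4,1-phenylene)]bis[(2R,3S)-2,3-dimethyl-4-oxobutanoate] F3. Under the step 4 conditions F3 is reduced and lactonises with loss of methanol to give 9.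

Step 4 (facial selectivity of the hydride addition that fixes the aryl-bearing lactone carbon). The fallback sets out from 7 and comes back at 9, replacing kinetic control by thermodynamic control. Reduce 7 with NaBH4 and lactonise; the mixture then contains the all-cis bis-lactone 5,5'-[(di-tert-butylsilanediyl)bis(oxy-3-methoxy-4,1-phenylene)]bis[(3R,4S,5R)-3,4-dimethyloxolan-2-one] F4. Treat it with CF3CO2H in CH2Cl2: the benzylic C5–O bond of each 5-aryl lactone ionises reversibly (para-siloxybenzyl cation, carboxylic acid as internal nucleophile) and the material drains into the more stable 4,5-trans lactone 9.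

Step 9 (fluoride-triggered one-pot etherification; the α-tosyloxy ketone can enolise and racemise, or eliminate, under basic fluoride). The fallback sets out from 13 and comes back at 20. Bu4NF buffered with AcOH removes the silylene to give the free phenol 4-[(2S,3S,4R,5S)-5-(4-benzyloxy-3-methoxyphenyl)-3,4-dimethyloxolan-2-yl]-2-methoxyphenol F5. Mitsunobu etherification (PPh3, DIAD, THF, 0 °C) of F5 with hydroxy ketone 17 forms the same aryl ether with inversion under non-basic conditions and without the tosylate, giving 20.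

**Further compounds**

F1 | step 3 | (2S,3R)-4-methoxy-2,3-dimethyl-4-oxobutanoic acid | OC(=O)[C@@H](C)[C@@H](C)C(=O)OC
F2 | step 3 | methyl (2R,3S)-4-chloro-2,3-dimethyl-4-oxobutanoate | ClC(=O)[C@@H](C)[C@@H](C)C(=O)OC
F3 | step 3 | dimethyl 4,4'-[(di-tert-butylsilanediyl)bis(oxy-3-methoxy-4,1-phenylene)]bis[(2R,3S)-2,3-dimethyl-4-oxobutanoate] | COC(=O)[C@H](C)[C@H](C)C(=O)c1ccc(O[Si](Oc2ccc(C(=O)[C@@H](C)[C@@H](C)C(=O)OC)cc2OC)(C(C)(C)C)C(C)(C)C)c(OC)c1
F4 | step 4 | 5,5'-[(di-tert-butylsilanediyl)bis(oxy-3-methoxy-4,1-phenylene)]bis[(3R,4S,5R)-3,4-dimethyloxolan-2-one] | O=C1O[C@@H](c2ccc(O[Si](Oc3ccc([C@@H]4OC(=O)[C@H](C)[C@@H]4C)cc3OC)(C(C)(C)C)C(C)(C)C)c(OC)c2)[C@@H](C)[C@H]1C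
F5 | step 9 | 4-[(2S,3S,4R,5S)-5-(4-benzyloxy-3-methoxyphenyl)-3,4-dimethyloxolan-2-yl]-2-methoxyphenol | COc1cc([C@H]2O[C@H](c3ccc(O)c(OC)c3)[C@@H](C)[C@H]2C)ccc1OCc1ccccc1
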